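**Assumption:** prismatomerin is the (E)-4-hydroxybenzylidene analogue of plumericin with the relative and absolute configuration shown in the given SMILES. Methyl propiolate adds to a lactol OH to give the (E)-β-alkoxyacrylate.

## Retrosynthetic overview
- The (E)-arylidene lactone comes from aldol condensation of the α-unsubstituted lactone with 4-silyloxybenzaldehyde.
- The THF ring, the γ-lactone, the quaternary C8–O and C11 all form in one SmI2 ketyl/β-alkoxyacrylate 5-exo cyclization and lactonization. The pyran-acetal oxygen tether delivers C11 to the face that puts the C8–O on the correct side.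
- The dihydropyran lactol forms by iridoid-type closure of a formylated cyclopentenone that carries a masked formylacetate side chain.
- The cyclopentene stereocentre C5 is set by Pd-catalysed desymmetrization of meso-3,5-diacetoxycyclopentene (the key symmetry-breaking step), and the arylidene comes from the aromatic feedstock 4-hydroxybenzaldehyde.
- Ring order: cyclopentene, then dihydropyran lactol, then THF and lactone together, then the exocyclic alkene.

## Route

**Step 1**
Reactants: 1, methyl 3,3-dimethoxypropanoate, `COC(=O)CC(OC)OC`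
Product: 2, silyl ketene acetal of 1, `COC(O[Si](C)(C)C(C)(C)C)=CC(OC)OC`
Conditions: LDA added to 1 and TBSCl, THF, −78 °C (internal quench to suppress β-elimination of MeO⁻)
Reagents that add atoms: TBSCl, `CC(C)(C)[Si](C)(C)Cl`
Why: the Si-trapped enolate is a storable soft C-nucleophile equivalent of the formylacetate anion, with the C3 aldehyde carried as a dimethyl acetal.

**Step 2**
Reactants: 3, cis-3,5-diacetoxycyclopent-1-ene (meso), `CC(=O)O[C@H]1C=C[C@@H](OC(C)=O)C1`; 2
Product: 4, methyl 2-(cis-4-acetoxycyclopent-2-en-1-yl)-3,3-dimethoxypropanoate, `COC(=O)C(C(OC)OC)[C@H]1C=C[C@@H](OC(C)=O)C1`, as side-chain epimers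
Conditions: Pd2(dba)3·CHCl3 (2.5 mol%), Trost DACH-phenyl ligand (7.5 mol%, as the single enantiomer that delivers 4), TBAT (5 mol%), THF, 0 °C, 3 in slight excess
Reagents that add atoms: none beyond 2, whose C6 unit is incorporated; the silyl group leaves as TBSOAc
Why: desymmetrizing Tsuji–Trost allylic alkylation in which the chiral Pd catalyst ionizes one enantiotopic acetate and the nucleophile attacks anti to Pd (net retention), setting C5 cis to the remaining C8–OAc; the side-chain CH becomes sp² later, so its configuration is irrelevant.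
Proposed new method: closest known reaction is the Trost desymmetrizing AAA of meso-cyclopentenediol derivatives with malonates, combined with fluoride-activated Pd allylation of silyl ketene acetals. Here the silicate transfers the formylacetate carbanion to the π-allyl-Pd, and the acetal protects the aldehyde from enolization.

**Step 3**
Reactants: 4
Product: 5, methyl 2-[(cis)-4-hydroxycyclopent-2-en-1-yl]-3,3-dimethoxypropanoate, `COC(=O)C(C(OC)OC)[C@H]1C=C[C@@H](O)C1`
Conditions: Novozym 435 (CAL-B), MeOH (3 equiv), MTBE, 25 °C
Reagents that add atoms: none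
Why: enzymatic methanolysis removes the acetate under neutral conditions, avoiding E1cB loss of MeOH from the β-alkoxy ester that K2CO3/MeOH could cause; no stereocentre is touched.

**Step 4**
Reactants: 5
Product: 6, methyl 2-[(4-oxocyclopent-2-en-1-yl)]-3,3-dimethoxypropanoate, `COC(=O)C(C(OC)OC)[C@H]1C=CC(=O)C1`
Conditions: Dess–Martin periodinane, NaHCO3, CH2Cl2, 0 °C
Reagents that add atoms: none
Why: Dess–Martin oxidation of the allylic alcohol gives the enone, which is needed both for C9 functionalization and as the ketyl precursor; C5 is untouched under these buffered conditions.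

**Step 5**
Reactants: 6
Product: 7, 5-(hydroxymethylene)-4-oxo-cyclopentenyl analogue, `COC(=O)C(C(OC)OC)[C@H]1C=CC(=O)C1=CO`
Conditions: LDA (1.05 equiv), THF, −78 °C; then HCO2Et (3 equiv), −78 → 0 °C; pH 7 buffer work-up
Reagents that add atoms: ethyl formate, `CCOC=O` (adds CHO)
Why: kinetic deprotonation occurs at the only enolizable ketone α'-carbon (C9), and Claisen formylation installs C1 at aldehyde level as a stable enol; C9 becomes sp², so its configuration is reset in Step 6.

**Step 6**
Reactants: 7
Product: 8, cis-fused 1-hydroxy cyclopenta[c]pyran lactol enone, `COC(=O)C1=CO[C@H](O)[C@@H]2C(=O)C=C[C@H]12`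
Conditions: 1 M aq. HCl/THF (1:4), 0 °C → 25 °C
Reagents that add atoms: water, `O` (one O is incorporated; 2 MeOH are lost)
Why: acetal hydrolysis followed by the iridoid-type lactol closure, with C9 epimerizing through the β-dicarbonyl enol to the thermodynamic cis-fused (H5/H9 cis) lactol, and C1 forming as an anomeric mixture.

**Step 7**
Reactants: 8; 9, methyl propiolate, `C#CC(=O)OC`
Product: 10, (E)-β-alkoxyacrylate mixed acetal, `COC(=O)C1=CO[C@H](O/C=C/C(=O)OC)[C@@H]2C(=O)C=C[C@H]12`
Conditions: 9 (1.5 equiv), N-methylmorpholine (1 equiv), CH2Cl2, 0 °C; separate anomers by chromatography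
Reagents that add atoms: none beyond 9
Why: amine-promoted oxa-Michael addition of the lactol OH to the propiolate (E-selective); only the anomer with the acrylate O cis to C9–C8 can cyclize in Step 8.

**Step 8**
Reactants: 10
Product: 11, dihydro-lactone (pentacyclic skeleton of plumericin, α-CH2), `COC(=O)C1=CO[C@@H]2O[C@H]3CC(=O)O[C@]34C=C[C@H]1[C@H]24`
Conditions: SmI2 (3 equiv), HMPA (12 equiv), t-BuOH (2 equiv), THF, −78 → 0 °C
Reagents that add atoms: none (two H come from t-BuOH; MeOH is lost on lactonization)
Why: the Sm ketyl at C8 adds 5-exo to the β-carbon (C11) of the tethered alkoxyacrylate, on the face carrying the C1–O tether. This fixes C8–C11 cis to C1, so the C8–O ends up on the opposite face as in the target. The Sm enolate is protonated, and the tertiary Sm alkoxide lactonizes onto the ester; cis-fusion of the lactone fixes C11.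
Proposed new method: the closest known reaction is the Fukuzawa/Molander SmI2 ketyl–acrylate coupling to γ-butyrolactones. The new features are the enone ketyl (the competing β-coupling at C6 would form a strained bicyclo[3.2.1] system) and the alkoxyacrylate acceptor, which places O-substitution on C11 and builds the THF ring at the same time.

**Step 9**
Reactants: 12, 4-hydroxybenzaldehyde, `O=Cc1ccc(O)cc1`
Product: 13, 4-(tert-butyldimethylsilyloxy)benzaldehyde, `O=Cc1ccc(O[Si](C)(C)C(C)(C)C)cc1`
Conditions: TBSCl, imidazole, DMF, 25 °C
Reagents that add atoms: TBSCl, `CC(C)(C)[Si](C)(C)Cl`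
Why: phenol protection so that the lithium enolate in Step 10 is not quenched.

**Step 10**
Reactants: 11; 13
Product: 14, β-hydroxy lactone aldol adduct (diastereomers at Cα and the carbinol), `COC(=O)C1=CO[C@@H]2O[C@H]3C(C(O)c4ccc(O[Si](C)(C)C(C)(C)C)cc4)C(=O)O[C@]34C=C[C@H]1[C@H]24`
Conditions: LDA (1.0 equiv), THF, −78 °C, then 13 (1.5 equiv), 1 h
Reagents that add atoms: none beyond 13
Why: lactone enolate aldol addition; both new stereocentres are destroyed in Step 11.

**Step 11**
Reactants: 14
Product: 15, TBS-protected prismatomerin, `COC(=O)C1=CO[C@@H]2O[C@H]3/C(=C\c4ccc(O[Si](C)(C)C(C)(C)C)cc4)C(=O)O[C@]34C=C[C@H]1[C@H]24`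
Conditions: MsCl, Et3N, CH2Cl2, 0 °C; then DBU, 25 °C
Reagents that add atoms: none
Why: mesylation then E1cB elimination gives the thermodynamically preferred (E)-arylidene (aryl cis to C11, trans to C=O); the acetals and the enol ether acrylate tolerate DBU.

**Step 12**
Reactants: 15
Product: 16, prismatomerin, `COC(=O)C1=CO[C@@H]2O[C@H]3/C(=C\c4ccc(O)cc4)C(=O)O[C@]34C=C[C@H]1[C@H]24`
Conditions: TBAF, AcOH (1:1), THF, 0 °C
Reagents that add atoms: none
Why: buffered fluoride removes the aryl silyl ether without base-induced lactone opening or alkene isomerization.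

## Compound list
1 | methyl 3,3-dimethoxypropanoate | `COC(=O)CC(OC)OC` | starting material
2 | TBS ketene acetal of 1 | `COC(O[Si](C)(C)C(C)(C)C)=CC(OC)OC` | intermediate (reagent)
3 | cis-3,5-diacetoxycyclopentene (meso) | `CC(=O)O[C@H]1C=C[C@@H](OC(C)=O)C1` | starting material
4 | methyl 2-(cis-4-acetoxycyclopent-2-enyl)-3,3-dimethoxypropanoate | `COC(=O)C(C(OC)OC)[C@H]1C=C[C@@H](OC(C)=O)C1` | intermediate
5 | the corresponding cis-4-hydroxy compound | `COC(=O)C(C(OC)OC)[C@H]1C=C[C@@H](O)C1` | intermediate
6 | the corresponding 4-oxo (enone) compound | `COC(=O)C(C(OC)OC)[C@H]1C=CC(=O)C1` | intermediate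
7 | C9-hydroxymethylene enone | `COC(=O)C(C(OC)OC)[C@H]1C=CC(=O)C1=CO` | intermediate
8 | cis-fused lactol enone | `COC(=O)C1=CO[C@H](O)[C@@H]2C(=O)C=C[C@H]12` | intermediate
9 | methyl propiolate | `C#CC(=O)OC` | starting material
10 | (E)-acrylate mixed acetal enone | `COC(=O)C1=CO[C@H](O/C=C/C(=O)OC)[C@@H]2C(=O)C=C[C@H]12` | intermediate
11 | dihydro-prismatomerin (α-CH2 lactone) | `COC(=O)C1=CO[C@@H]2O[C@H]3CC(=O)O[C@]34C=C[C@H]1[C@H]24` | intermediate
12 | 4-hydroxybenzaldehyde | `O=Cc1ccc(O)cc1` | starting material
13 | 4-(TBSO)benzaldehyde | `O=Cc1ccc(O[Si](C)(C)C(C)(C)C)cc1` | intermediate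
14 | aldol adduct | `COC(=O)C1=CO[C@@H]2O[C@H]3C(C(O)c4ccc(O[Si](C)(C)C(C)(C)C)cc4)C(=O)O[C@]34C=C[C@H]1[C@H]24` | intermediate
15 | TBS-prismatomerin | `COC(=O)C1=CO[C@@H]2O[C@H]3/C(=C\c4ccc(O[Si](C)(C)C(C)(C)C)cc4)C(=O)O[C@]34C=C[C@H]1[C@H]24` | intermediate
16 | prismatomerin | `COC(=O)C1=CO[C@@H]2O[C@H]3/C(=C\c4ccc(O)cc4)C(=O)O[C@]34C=C[C@H]1[C@H]24` | target

## Totals
- Total steps: 12.
- Longest linear sequence: 11 steps (Steps 1–8, 10, 11, 12); Step 9 is a separate one-step branch.

## Three steps most likely to fail
1. **Step 2 (Pd desymmetrization with the ketene acetal).** Risks are β-elimination of the enolate, bis-substitution and modest ee. Fallback: enzymatic desymmetrization of 3 to the monoacetate, conversion to the methyl carbonate, Pd/dimethyl malonate, Krapcho decarboxylation, then Mukaiyama orthoformate alkylation of the ester's silyl ketene acetal to reach 5.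
2. **Step 6 (lactol closure).** The lactol OH is β to a ketone with an acidic C9–H, so it can dehydrate to the conjugated 4H-pyran enone, which would racemize at C5. Fallback: accept that 4H-pyran, but generate it under mild conditions and add the C1–O11 unit by Lewis-acid oxa-Michael addition of methyl 3-hydroxyacrylate coupled to the SmI2 cyclization in one pot, so the unfavourable oxa-Michael equilibrium is drained by irreversible ketyl trapping.
3. **Step 8 (SmI2 cascade).** Risks are enone ketyl β-coupling, over-reduction of the pyran acrylate, and an anomer mismatch. Fallback: a Broka–Shen-type route in which Sn→Li exchange of a C1–O–CH(SnBu3)CH2CO2tBu tether generates an α-alkoxyalkyllithium that adds intramolecularly to the C8 ketone, followed by lactonization.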